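## Analysis of the target

Compound 28 is a trans-fused octahydro-2H-chromene: a cyclohexane and a tetrahydropyran that share the C8–C9 bond. The numbering used here is: C10 = ring carbon with CH3 and the CH2CO2H arm (C1–C2); C5 = ring CH carrying C4, the C(CH3)2 carbon of the acid C3; C6, C7 = ring CH2; C8 = ring-fusion C(CH3)O; C9 = ring-fusion CH; C11, C12 = pyran CH2; C13 = OC(CH3)(vinyl); C14=C15 = vinyl group.

There are five stereocentres. C5, C10, C9 and C8 are contiguous on the carbocycle (5R,10S,9R,8R) and C13 (R) lies across the ring oxygen from C8. C8, C10 and C13 are fully substituted, and C10 is an all-carbon quaternary centre. The methyl groups on C10, C8 and C13 are axial on one face and H-5 and H-9 lie on the other, so the ring fusion is trans, the C4 arm, the C1 arm and the vinyl group are equatorial, and the two carboxyl arms are trans to each other.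

The ether oxygen joins two tertiary carbons and C13 is also allylic, so strong acid can ionise the C13–O bond and scramble C13. The C3 carboxyl group sits on a quaternary carbon and resists attack at its carbonyl group.

The synthesis is hard for two reasons. C13 carries two small, similar groups (CH3 and vinyl) and is insulated from the ring stereocentres, so substrate control there is weak. C8 needs its oxygen equatorial, whereas a methyl nucleophile would approach a C8 ketone from the equatorial side, away from the axial C10 methyl group.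

The strategy rests on the 1,3-relationship of C13 and C8 through oxygen. C13, with its CH3 group and its two-carbon arm C14–C15, is the tertiary carbon of the epoxide of an (E)-3-methylallylic alcohol. The C8 hydroxyl can displace the epoxide oxygen at C13 with inversion, which closes the pyran ring and leaves a 14,15-diol as precursor of the vinyl group.

## Retrosynthetic reasoning

**28 from 27.** Both acids are unmasked last from the dimethyl ester 27. Methyl esters survive every earlier step and can be cleaved at the O–CH3 bond without acid, which protects the tertiary allylic ether and does not depend on access to the hindered C3 carbonyl.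

**27 from 25 via 26.** The C14=C15 double bond is traced back to the 14,15-diol 25 through the cyclic thiocarbonate 26 (Corey–Winter olefination). The diol is exactly what an epoxide opening at C13 leaves behind, so no extra functional-group change is needed.

**25 from 24 (key disconnection).** The O–C13 bond is cut. This is the only bond whose formation can transfer a reagent-made configuration to C13 stereospecifically. Cutting O–C8 instead would need a cation or an addition at a ring carbon whose facial bias opposes the required equatorial oxygen. The forward step has to make the C8 hydroxyl of epoxy alcohol 24 attack the tertiary epoxide carbon with inversion, in the 6-exo mode.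

**24 from 23.** The epoxide oxygen comes from Sharpless epoxidation of the (E)-allylic alcohol 23. The chiral ligand, not the distant ring, decides C13 and C14.

**23 from 21, and 21 from 17 via 18 and 20.** In 23 the C13–CH3 and C14–C15 bonds are cut together: syn methylmetalation of the terminal alkyne 21 and capture by a one-carbon electrophile fix the E geometry. The alkyne is the one-carbon homologue of the aldehyde that exists as lactol 20, which comes from diol 18 and silyl ether 17. The side-chain alkene must come late because it would not survive the hydroboration and hydration used on the ring.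

**17 from 15, and 15 from 14.** The C8–O bond is made by Markovnikov hydration of the exocyclic alkene 15, not by methyl addition to ketone 14. In the hydration the oxygen enters along the open equatorial path and the carbon that becomes the methyl group is already in place. Alkene 15 is the methylenation product of 14.

**14 from 11 via 13.** The C8 oxygen and H-9 are introduced by hydroboration–oxidation of the C8=C9 alkene 11 to alcohol 13, then oxidation. Ketone 14 also makes C9 epimerisable, a thermodynamic safeguard for the equatorial side chain.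

**11 from 8 and 9, and 8 from 6.** The C9–C11 bond is cut between an sp2 and an sp3 carbon: enol triflate 8 is coupled with the alkylborane from alkene 9. Triflate 8 comes from ketone 6, which can only enolise towards C8 because C10 is quaternary.

**6 from 3 and 4, and 3 from 1 and 2.** The C10–C1 bond is cut (alkylation of the enolate of 3 with 4, anti to the C5 substituent), then the C5–C4 bond (catalyst-controlled conjugate addition of 2 to 1). This sets C5 and C10 and delivers both carboxyl arms at the right oxidation level from the start.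

## Alternatives that were turned down

**Alternative 1:** This cuts the C4–C5 and C10–C1 bonds on the ring of 1 in a three-component union. In the forward step a chiral oxazaborolidinium Lewis acid guides 2 to C5 of 1, and the enolate released from the silyl enol ether is alkylated at C10 by tert-butyl bromoacetate A2 to give keto diester A1.
- For: two C–C bonds and two adjacent stereocentres, one of them the all-carbon quaternary C10, arise in one operation from cheap materials. Absolute control comes from the catalyst and relative control from the C5 substituent.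
- Against: as a strategy it ends at A1. C8, C9, C13 and the whole pyran ring are left open, and the hardest centre, C13, would fall to later substrate-controlled chemistry. The tert-butyl ester of A1 must eventually be removed with acid, which endangers the tertiary allylic ether.
- Comparison: for building the carbocycle with C5 and C10 it is as strong as anything available, and the chosen route uses the same type of reaction in steps 1 and 2 (with 4 in place of A2). What the chosen strategy adds is a reagent-controlled, stereospecific answer for C13.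

**Alternative 2:** This cuts C9–C10 and C8–O in one cascade from the open-chain hydroxy diene A4. In the forward step a cobalt hydride made from Co(salen) A5 (divalent cobalt), a hydrosilane and an N-fluoropyridinium oxidant transfers a hydrogen atom to the 1,1-disubstituted alkene. The C10 radical closes 6-endo onto the C8=C9 alkene, the C8 radical is oxidised to the cation, and the C13 hydroxyl captures it to give bicyclic ether A3.
- For: both rings, two bonds and three stereocentres (C8, C9, C10) form in one step. C13 enters as a pre-formed tertiary alcohol and is not touched. On bonds formed per step and on step count for ring construction it is clearly stronger than the chosen route.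
- Against: A4 needs two remote stereocentres (C5 and C13) made by separate asymmetric operations, and a tertiary alcohol with CH3 and two CH2 arms is hard to make enantiopure. In the cascade the C5 centre alone must control the face of the C10 radical. Hydrogen transfer must choose between two alkenes of similar reactivity. The C8 cation can lose a proton or be captured from either face. Afterwards the silyloxyethyl group of A3 still has to become vinyl (about three steps).
- Comparison: the chosen route is longer, but each stereocentre is set by one predictable element and C13 by a stereospecific substitution. Its risk sits in one ring closure of a known type, not in a cascade with four selectivity questions.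

**Alternative 3:** This cuts C12–C13 and C8–O by a [4+2] cycloaddition between the diene A7 (C12=C11–C9=C8) and the ketone carbonyl of ethyl pyruvate A8. In the forward step Cu(OTf)2 A9 (divalent copper) with a chiral bis(oxazoline) ligand chelates A8, and the cycloaddition gives dihydropyran A6.
- For: it is convergent, it forms the pyran ring with C8 and C13 in one step under catalyst control, the C13 ester is a handle for the vinyl group, and the C9=C11 alkene can be hydrogenated to install H-9. On convergence and probably by three or four steps it is stronger than the chosen route.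
- Against: A7 carries no donor group, its C8 terminus is fully substituted, and its s-cis form is crowded by the C8 methyl group and the quaternary C10. With such dienes an activated ketone tends to react by the carbonyl-ene path, for which the C8 methyl and C7 hydrogens are well placed. Catalyst and substrate may disagree on the face at C8. Afterwards three different esters in A6 must be told apart, and its tert-butyl ester needs acid for removal.
- Comparison: the key step lies outside secure precedent for this diene class, whereas the chosen ring closure is an established reaction type and avoids ester differentiation.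

Key step: step 14

Assumption: in step 1 the (S)-configured oxazaborolidinium catalyst is taken to deliver the nucleophile to the face of C5 that leads to (R)-3; if the sense of induction is the opposite, the (R)-catalyst is used.

## Route

Step 1
Reactants: 1 2-methylcyclohex-2-en-1-one; 2 1-methoxy-2-methyl-1-(trimethylsilyloxy)prop-1-ene
Product: 3 methyl 2-methyl-2-[(1R)-2-methyl-3-(trimethylsilyloxy)cyclohex-2-en-1-yl]propanoate
Conditions: (S)-1-(o-tolyl)-3,3-diphenyltetrahydropyrrolo[1,2-c][1,3,2]oxazaborole (20 mol %), HNTf2 (20 mol %), Ph3PO (25 mol %), toluene, −20 °C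
Reagents that add atoms: none
Why: Catalytic enantioselective Mukaiyama–Michael addition: the enone bound to the chiral oxazaborolidinium ion is attacked at C5 on the face left open by the catalyst, which sets C5 (R); silyl transfer to the enolate oxygen gives the tetrasubstituted silyl enol ether with the C9=C10 double bond fixed in place.

Step 2
Reactants: 3 methyl 2-methyl-2-[(1R)-2-methyl-3-(trimethylsilyloxy)cyclohex-2-en-1-yl]propanoate; 4 methyl bromoacetate
Product: 6 methyl 2-[(1S,2R)-2-(1-methoxy-2-methyl-1-oxopropan-2-yl)-1-methyl-6-oxocyclohexyl]acetate, via ammonium enolate 5 (not isolated)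
Conditions: BnMe3NF (anhydrous), 4 Å MS, THF, −20 °C → rt
Reagents that add atoms: none
Why: Fluoride-induced desilylation gives a regiodefined ammonium enolate without touching the hindered ester (regiospecific alkylation of a silyl enol ether); bromoacetate 4 alkylates C10 on the face opposite to the bulky C5 substituent, which sets the quaternary centre C10 (S) with the acetate arm trans to the C4 arm.

Step 3
Reactants: 6 methyl 2-[(1S,2R)-2-(1-methoxy-2-methyl-1-oxopropan-2-yl)-1-methyl-6-oxocyclohexyl]acetate
Product: 8 methyl 2-[(1S,6R)-6-(1-methoxy-2-methyl-1-oxopropan-2-yl)-1-methyl-2-(trifluoromethanesulfonyloxy)cyclohex-2-en-1-yl]acetate, via potassium enolate 7 (not isolated)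
Conditions: KN(SiMe3)2, THF, −78 °C; then PhNTf2, −78 → 0 °C
Reagents that add atoms: N-phenylbis(trifluoromethanesulfonimide), O=S(=O)(N(c1ccccc1)S(=O)(=O)C(F)(F)F)C(F)(F)F
Why: C10 is quaternary, so the ketone can enolise only towards C8; O-sulfonylation of the potassium enolate gives the C8=C9 enol triflate (kinetic enol triflate formation), and the ester α-hydrogens are far less acidic than those of the ketone.

Step 4
Reactants: 8 methyl 2-[(1S,6R)-6-(1-methoxy-2-methyl-1-oxopropan-2-yl)-1-methyl-2-(trifluoromethanesulfonyloxy)cyclohex-2-en-1-yl]acetate; 9 allyloxy(tert-butyl)dimethylsilane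
Product: 11 methyl 2-[(1S,6R)-2-[3-(tert-butyldimethylsilyloxy)propyl]-6-(1-methoxy-2-methyl-1-oxopropan-2-yl)-1-methylcyclohex-2-en-1-yl]acetate, via B-alkyl-9-BBN 10 (not isolated)
Conditions: 9-BBN, THF, rt; then 8, PdCl2(dppf) (5 mol %), K3PO4 (aq), DMF, 50 °C
Reagents that add atoms: none
Why: B-alkyl Suzuki–Miyaura coupling: 9-BBN adds to the terminal alkene of 9 at its CH2 end, and the primary alkyl group is transferred through zerovalent palladium to the enol triflate, which forms C9–C11 and leaves the double bond at C8=C9; esters and silyl ether are inert.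

Step 5
Reactants: 11 methyl 2-[(1S,6R)-2-[3-(tert-butyldimethylsilyloxy)propyl]-6-(1-methoxy-2-methyl-1-oxopropan-2-yl)-1-methylcyclohex-2-en-1-yl]acetate
Product: 13 methyl 2-[(1S,2R,3R,6R)-2-[3-(tert-butyldimethylsilyloxy)propyl]-3-hydroxy-6-(1-methoxy-2-methyl-1-oxopropan-2-yl)-1-methylcyclohexyl]acetate, via C8 alkylborane 12 (not isolated)
Conditions: BH3·THF, THF, 0 °C → rt; then NaBO3·4H2O, H2O, rt
Reagents that add atoms: sodium perborate, [Na+].[O-]OB=O
Why: Hydroboration–oxidation: boron adds to the less substituted C8 and hydrogen to C9, syn and from the face opposite to the pseudoaxial C10 methyl group, which places H-9 trans to that methyl group (C9, R); perborate oxidises the C–B bond with retention and spares the methyl esters, which BH3 reduces much more slowly than it adds to the alkene.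

Step 6
Reactants: 13 methyl 2-[(1S,2R,3R,6R)-2-[3-(tert-butyldimethylsilyloxy)propyl]-3-hydroxy-6-(1-methoxy-2-methyl-1-oxopropan-2-yl)-1-methylcyclohexyl]acetate
Product: 14 methyl 2-[(1S,2R,6R)-2-[3-(tert-butyldimethylsilyloxy)propyl]-6-(1-methoxy-2-methyl-1-oxopropan-2-yl)-1-methyl-3-oxocyclohexyl]acetate
Conditions: Dess–Martin periodinane, NaHCO3, CH2Cl2, 0 °C → rt
Reagents that add atoms: none
Why: Dess–Martin oxidation of the secondary alcohol under buffered conditions; the C9 side chain is equatorial, so the configuration from step 5 is also the thermodynamic one, and any C9 epimer can be equilibrated with a mild base through the enol.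

Step 7
Reactants: 14 methyl 2-[(1S,2R,6R)-2-[3-(tert-butyldimethylsilyloxy)propyl]-6-(1-methoxy-2-methyl-1-oxopropan-2-yl)-1-methyl-3-oxocyclohexyl]acetate
Product: 15 methyl 2-[(1R,2S,6R)-2-[3-(tert-butyldimethylsilyloxy)propyl]-6-(1-methoxy-2-methyl-1-oxopropan-2-yl)-1-methyl-3-methylidenecyclohexyl]acetate
Conditions: Ph3PCH3Br, KN(SiMe3)2, THF, 0 °C → rt
Reagents that add atoms: methyltriphenylphosphonium bromide, C[P+](c1ccccc1)(c1ccccc1)c1ccccc1.[Br-]
Why: Wittig methylenation of a ketone in the presence of esters, which the non-stabilised ylide does not attack; C9 stays at its thermodynamic configuration even if the ketone is enolised reversibly (the descriptors at C9 and C10 change only because the priorities change).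

Step 8
Reactants: 15 methyl 2-[(1R,2S,6R)-2-[3-(tert-butyldimethylsilyloxy)propyl]-6-(1-methoxy-2-methyl-1-oxopropan-2-yl)-1-methyl-3-methylidenecyclohexyl]acetate
Product: 17 methyl 2-[(1S,2R,3R,6R)-2-[3-(tert-butyldimethylsilyloxy)propyl]-3-hydroxy-6-(1-methoxy-2-methyl-1-oxopropan-2-yl)-1,3-dimethylcyclohexyl]acetate, via organomercurial 16 (not isolated)
Conditions: Hg(OAc)2, THF/H2O, rt; then NaBH4, NaOH (aq), 0 °C
Reagents that add atoms: water, O
Why: Oxymercuration–demercuration (Markovnikov hydration): water attacks the tertiary carbon C8 of the mercurinium ion along the equatorial path because the axial one is blocked by the syn-axial C10 methyl group, which gives the equatorial hydroxyl and, after reductive removal of mercury, the axial methyl group at C8 (R); NaBH4 does not reduce the esters under these conditions.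

Step 9
Reactants: 17 methyl 2-[(1S,2R,3R,6R)-2-[3-(tert-butyldimethylsilyloxy)propyl]-3-hydroxy-6-(1-methoxy-2-methyl-1-oxopropan-2-yl)-1,3-dimethylcyclohexyl]acetate
Product: 18 methyl 2-[(1S,2R,3R,6R)-3-hydroxy-2-(3-hydroxypropyl)-6-(1-methoxy-2-methyl-1-oxopropan-2-yl)-1,3-dimethylcyclohexyl]acetate
Conditions: Bu4NF, THF, 0 °C → rt
Reagents that add atoms: none
Why: Fluoride cleavage of the primary silyl ether; the tertiary alcohol and both esters are unaffected.

Step 10
Reactants: 18 methyl 2-[(1S,2R,3R,6R)-3-hydroxy-2-(3-hydroxypropyl)-6-(1-methoxy-2-methyl-1-oxopropan-2-yl)-1,3-dimethylcyclohexyl]acetate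
Product: 20 methyl 2-[(4aR,5S,6R,8aR)-2-hydroxy-5-(2-methoxy-2-oxoethyl)-5,8a-dimethyl-octahydro-2H-chromen-6-yl]-2-methylpropanoate (lactol, both anomers), via hydroxy aldehyde 19 (not isolated)
Conditions: (COCl)2, DMSO, CH2Cl2, −78 °C; then Et3N, −78 → 0 °C
Reagents that add atoms: none
Why: Swern oxidation of the primary alcohol at low temperature, where the hindered tertiary hydroxyl does not react; the δ-hydroxy aldehyde closes to the six-membered lactol only after the oxidant is consumed, so no lactone forms.

Step 11
Reactants: 20 methyl 2-[(4aR,5S,6R,8aR)-2-hydroxy-5-(2-methoxy-2-oxoethyl)-5,8a-dimethyl-octahydro-2H-chromen-6-yl]-2-methylpropanoate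
Product: 21 methyl 2-[(1S,2R,3R,6R)-2-(but-3-yn-1-yl)-3-hydroxy-6-(1-methoxy-2-methyl-1-oxopropan-2-yl)-1,3-dimethylcyclohexyl]acetate
Conditions: dimethyl (1-diazo-2-oxopropyl)phosphonate, K2CO3, MeOH, rt
Reagents that add atoms: dimethyl (1-diazo-2-oxopropyl)phosphonate, CC(=O)C(=[N+]=[N-])P(=O)(OC)OC
Why: Ohira–Bestmann (Seyferth–Gilbert) homologation: the lactol reacts through its open hydroxy aldehyde form with the diazomethylphosphonate anion, and the alkylidene carbene rearranges to the terminal alkyne; K2CO3 in methanol leaves methyl esters unchanged.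

Step 12
Reactants: 21 methyl 2-[(1S,2R,3R,6R)-2-(but-3-yn-1-yl)-3-hydroxy-6-(1-methoxy-2-methyl-1-oxopropan-2-yl)-1,3-dimethylcyclohexyl]acetate
Product: 23 methyl 2-[(1S,2R,3R,6R)-3-hydroxy-2-[(3E)-5-hydroxy-3-methylpent-3-en-1-yl]-6-(1-methoxy-2-methyl-1-oxopropan-2-yl)-1,3-dimethylcyclohexyl]acetate, via alkenylalane 22 (not isolated)
Conditions: Me3Al, Cp2ZrCl2, H2O (1 equiv), CH2Cl2, −23 °C; then (CH2O)n, −23 °C → rt
Reagents that add atoms: trimethylaluminium, C[Al](C)C; formaldehyde (from paraformaldehyde), C=O
Why: Zirconium-catalysed Negishi carboalumination: CH3 and aluminium add syn across the terminal alkyne with CH3 on the internal carbon C13, and the alkenylalane adds to formaldehyde with retention, which fixes the (E)-alkene; the low-temperature water-accelerated variant keeps the hindered methyl esters out of reach of Me3Al, and the tertiary hydroxyl is masked as its aluminium alkoxide.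

Step 13
Reactants: 23 methyl 2-[(1S,2R,3R,6R)-3-hydroxy-2-[(3E)-5-hydroxy-3-methylpent-3-en-1-yl]-6-(1-methoxy-2-methyl-1-oxopropan-2-yl)-1,3-dimethylcyclohexyl]acetate
Product: 24 methyl 2-[(1S,2R,3R,6R)-3-hydroxy-2-{2-[(2S,3S)-3-(hydroxymethyl)-2-methyloxiran-2-yl]ethyl}-6-(1-methoxy-2-methyl-1-oxopropan-2-yl)-1,3-dimethylcyclohexyl]acetate
Conditions: Ti(OiPr)4 (10 mol %), L-(+)-diethyl tartrate (12 mol %), t-BuOOH, 4 Å MS, CH2Cl2, −20 °C
Reagents that add atoms: tert-butyl hydroperoxide, CC(C)(C)OO
Why: Sharpless asymmetric epoxidation of an (E)-3-methylallylic alcohol: with L-(+)-diethyl tartrate the oxygen is delivered to the face that gives the (13S,14S)-epoxide, as for other (E)-3-methyl-2-alken-1-ols; C13 and C14 are set by the reagent, independent of the remote ring stereocentres, and any cyclisation that already begins on titanium leads to the same product as step 14.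

Step 14
Reactants: 24 methyl 2-[(1S,2R,3R,6R)-3-hydroxy-2-{2-[(2S,3S)-3-(hydroxymethyl)-2-methyloxiran-2-yl]ethyl}-6-(1-methoxy-2-methyl-1-oxopropan-2-yl)-1,3-dimethylcyclohexyl]acetate
Product: 25 methyl 2-[(2R,4aR,5S,6R,8aR)-2-[(1S)-1,2-dihydroxyethyl]-5-(2-methoxy-2-oxoethyl)-2,5,8a-trimethyl-octahydro-2H-chromen-6-yl]-2-methylpropanoate
Conditions: (±)-camphor-10-sulfonic acid (10 mol %), CH2Cl2, 0 °C → rt
Reagents that add atoms: none
Why: The sulfonic acid activates the epoxide oxygen, the bond to the more substituted carbon C13 lengthens, and the C8 hydroxyl attacks C13 from the side opposite to the departing oxygen in a chair-like transition state. The closest known reaction type is the acid-catalysed exo-selective cyclisation of hydroxy epoxides, that is, the opening of a 2,3-epoxy alcohol at its C3 carbon by an internal hydroxyl, which is widely used for tetrahydropyran and tetrahydrofuran rings. The pyran ring closes in the 6-exo-tet mode, and O–C13 is the one skeletal bond formed. C13 is the new ring stereocentre; it is controlled only by the epoxide configuration from step 13 and is formed with inversion, (13S)-epoxide to (13R)-ether, while C14 keeps its configuration. The step needs regioselectivity for C13 over C14, and both ring size (six against seven) and charge stabilisation at the tertiary carbon point to C13. It needs stereospecificity, which is secured because the oxygen on C14 destabilises a free cation at C13, so that the opening stays SN2-like. In the chair the C13 methyl group is axial and the larger dihydroxyethyl arm equatorial, the less strained of the two arrangements next to the axial C8 methyl group. The primary C15 hydroxyl could only form an oxetane and the esters are remote, so neither competes.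

Step 15
Reactants: 25 methyl 2-[(2R,4aR,5S,6R,8aR)-2-[(1S)-1,2-dihydroxyethyl]-5-(2-methoxy-2-oxoethyl)-2,5,8a-trimethyl-octahydro-2H-chromen-6-yl]-2-methylpropanoate
Product: 26 methyl 2-[(2R,4aR,5S,6R,8aR)-5-(2-methoxy-2-oxoethyl)-2,5,8a-trimethyl-2-[(4S)-2-sulfanylidene-1,3-dioxolan-4-yl]-octahydro-2H-chromen-6-yl]-2-methylpropanoate
Conditions: 1,1′-thiocarbonyldiimidazole, DMAP (cat.), THF, 60 °C
Reagents that add atoms: 1,1′-thiocarbonyldiimidazole, S=C(n1ccnc1)n1ccnc1
Why: Formation of the five-membered cyclic thiocarbonate from the 1,2-diol (first stage of the Corey–Winter olefination); no other hydroxyl is left in the molecule.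

Step 16
Reactants: 26 methyl 2-[(2R,4aR,5S,6R,8aR)-5-(2-methoxy-2-oxoethyl)-2,5,8a-trimethyl-2-[(4S)-2-sulfanylidene-1,3-dioxolan-4-yl]-octahydro-2H-chromen-6-yl]-2-methylpropanoate
Product: 27 methyl 2-[(2R,4aR,5S,6R,8aR)-2-ethenyl-5-(2-methoxy-2-oxoethyl)-2,5,8a-trimethyl-octahydro-2H-chromen-6-yl]-2-methylpropanoate
Conditions: 1,3-dimethyl-2-phenyl-1,3,2-diazaphospholidine, THF, 40 °C
Reagents that add atoms: none
Why: Corey–Winter olefination: the phosphorus reagent removes sulfur and the resulting carbene fragments with loss of CO2 to the terminal alkene; C13 is not touched, and the neutral, mild conditions spare the tertiary allylic ether and the esters.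

Step 17
Reactants: 27 methyl 2-[(2R,4aR,5S,6R,8aR)-2-ethenyl-5-(2-methoxy-2-oxoethyl)-2,5,8a-trimethyl-octahydro-2H-chromen-6-yl]-2-methylpropanoate
Product: 28 2-[(2R,4aR,5S,6R,8aR)-5-(carboxymethyl)-2-ethenyl-2,5,8a-trimethyl-octahydro-2H-chromen-6-yl]-2-methylpropanoic acid
Conditions: NaSEt, DMF, 90 °C; then dilute HCl, 0 °C, pH 3–4
Reagents that add atoms: none
Why: SN2 demethylation of both methyl esters by thiolate at the O-methyl carbon, which does not depend on the steric hindrance around the C3 carbonyl group; only a cold, dilute acid work-up meets the tertiary allylic ether, and no stereocentre is epimerisable.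

## Compound list

1 | 2-methylcyclohex-2-en-1-one | CC1=CCCCC1=O | starting material
2 | 1-methoxy-2-methyl-1-(trimethylsilyloxy)prop-1-ene | COC(O[Si](C)(C)C)=C(C)C | starting material
3 | methyl 2-methyl-2-[(1R)-2-methyl-3-(trimethylsilyloxy)cyclohex-2-en-1-yl]propanoate | C[Si](C)(C)OC1=C(C)[C@H](C(C)(C)C(=O)OC)CCC1 | intermediate
4 | methyl bromoacetate | BrCC(=O)OC | starting material
5 | benzyltrimethylammonium enolate derived from 3 (C9–O enolate, C9=C10) | C[N+](C)(C)Cc1ccccc1.[O-]C1=C(C)[C@H](C(C)(C)C(=O)OC)CCC1 | intermediate (not isolated)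
6 | methyl 2-[(1S,2R)-2-(1-methoxy-2-methyl-1-oxopropan-2-yl)-1-methyl-6-oxocyclohexyl]acetate | O=C1[C@@](C)(CC(=O)OC)[C@H](C(C)(C)C(=O)OC)CCC1 | intermediate
7 | potassium enolate of 6 (C8=C9) | [K+].[O-]C1[C@@](C)(CC(=O)OC)[C@H](C(C)(C)C(=O)OC)CCC=1 | intermediate (not isolated)
8 | methyl 2-[(1S,6R)-6-(1-methoxy-2-methyl-1-oxopropan-2-yl)-1-methyl-2-(trifluoromethanesulfonyloxy)cyclohex-2-en-1-yl]acetate | FC(F)(F)S(=O)(=O)OC1[C@@](C)(CC(=O)OC)[C@H](C(C)(C)C(=O)OC)CCC=1 | intermediate
9 | allyloxy(tert-butyl)dimethylsilane | C=CCO[Si](C)(C)C(C)(C)C | starting material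
10 | B-[3-(tert-butyldimethylsilyloxy)propyl]-9-borabicyclo[3.3.1]nonane | CC(C)(C)[Si](C)(C)OCCCB1C2CCCC1CCC2 | intermediate (not isolated)
11 | methyl 2-[(1S,6R)-2-[3-(tert-butyldimethylsilyloxy)propyl]-6-(1-methoxy-2-methyl-1-oxopropan-2-yl)-1-methylcyclohex-2-en-1-yl]acetate | CC(C)(C)[Si](C)(C)OCCCC1[C@@](C)(CC(=O)OC)[C@H](C(C)(C)C(=O)OC)CCC=1 | intermediate
12 | C8 alkylborane (13 with BH2 in place of OH, same configuration) | CC(C)(C)[Si](C)(C)OCCC[C@@H]1[C@@](C)(CC(=O)OC)[C@H](C(C)(C)C(=O)OC)CC[C@H]1B | intermediate (not isolated)
13 | methyl 2-[(1S,2R,3R,6R)-2-[3-(tert-butyldimethylsilyloxy)propyl]-3-hydroxy-6-(1-methoxy-2-methyl-1-oxopropan-2-yl)-1-methylcyclohexyl]acetate | CC(C)(C)[Si](C)(C)OCCC[C@@H]1[C@@](C)(CC(=O)OC)[C@H](C(C)(C)C(=O)OC)CC[C@H]1O | intermediate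
14 | methyl 2-[(1S,2R,6R)-2-[3-(tert-butyldimethylsilyloxy)propyl]-6-(1-methoxy-2-methyl-1-oxopropan-2-yl)-1-methyl-3-oxocyclohexyl]acetate | CC(C)(C)[Si](C)(C)OCCC[C@@H]1[C@@](C)(CC(=O)OC)[C@H](C(C)(C)C(=O)OC)CCC1=O | intermediate
15 | methyl 2-[(1R,2S,6R)-2-[3-(tert-butyldimethylsilyloxy)propyl]-6-(1-methoxy-2-methyl-1-oxopropan-2-yl)-1-methyl-3-methylidenecyclohexyl]acetate | CC(C)(C)[Si](C)(C)OCCC[C@@H]1[C@@](C)(CC(=O)OC)[C@H](C(C)(C)C(=O)OC)CCC1=C | intermediate
16 | organomercurial (17 with CH2HgOAc in place of the C8 methyl group, same configuration) | CC(C)(C)[Si](C)(C)OCCC[C@@H]1[C@@](C)(CC(=O)OC)[C@H](C(C)(C)C(=O)OC)CC[C@@]1(C[Hg]OC(C)=O)O | intermediate (not isolated)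
17 | methyl 2-[(1S,2R,3R,6R)-2-[3-(tert-butyldimethylsilyloxy)propyl]-3-hydroxy-6-(1-methoxy-2-methyl-1-oxopropan-2-yl)-1,3-dimethylcyclohexyl]acetate | CC(C)(C)[Si](C)(C)OCCC[C@@H]1[C@@](C)(CC(=O)OC)[C@H](C(C)(C)C(=O)OC)CC[C@@]1(C)O | intermediate
18 | methyl 2-[(1S,2R,3R,6R)-3-hydroxy-2-(3-hydroxypropyl)-6-(1-methoxy-2-methyl-1-oxopropan-2-yl)-1,3-dimethylcyclohexyl]acetate | OCCC[C@@H]1[C@@](C)(CC(=O)OC)[C@H](C(C)(C)C(=O)OC)CC[C@@]1(C)O | intermediate
19 | open hydroxy aldehyde (18 with CHO in place of CH2OH) | O=CCC[C@@H]1[C@@](C)(CC(=O)OC)[C@H](C(C)(C)C(=O)OC)CC[C@@]1(C)O | intermediate (not isolated)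
20 | methyl 2-[(4aR,5S,6R,8aR)-2-hydroxy-5-(2-methoxy-2-oxoethyl)-5,8a-dimethyl-octahydro-2H-chromen-6-yl]-2-methylpropanoate (both anomers) | OC1CC[C@@H]2[C@@](C)(CC(=O)OC)[C@H](C(C)(C)C(=O)OC)CC[C@@]2(C)O1 | intermediate
21 | methyl 2-[(1S,2R,3R,6R)-2-(but-3-yn-1-yl)-3-hydroxy-6-(1-methoxy-2-methyl-1-oxopropan-2-yl)-1,3-dimethylcyclohexyl]acetate | C#CCC[C@@H]1[C@@](C)(CC(=O)OC)[C@H](C(C)(C)C(=O)OC)CC[C@@]1(C)O | intermediate
22 | (E)-alkenyldimethylalane (23 with AlMe2 in place of CH2OH; C8 oxygen as O–AlMe2) | C[Al](C)/C=C(\C)CC[C@@H]1[C@@](C)(CC(=O)OC)[C@H](C(C)(C)C(=O)OC)CC[C@@]1(C)O[Al](C)C | intermediate (not isolated)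
23 | methyl 2-[(1S,2R,3R,6R)-3-hydroxy-2-[(3E)-5-hydroxy-3-methylpent-3-en-1-yl]-6-(1-methoxy-2-methyl-1-oxopropan-2-yl)-1,3-dimethylcyclohexyl]acetate | OC/C=C(\C)CC[C@@H]1[C@@](C)(CC(=O)OC)[C@H](C(C)(C)C(=O)OC)CC[C@@]1(C)O | intermediate
24 | methyl 2-[(1S,2R,3R,6R)-3-hydroxy-2-{2-[(2S,3S)-3-(hydroxymethyl)-2-methyloxiran-2-yl]ethyl}-6-(1-methoxy-2-methyl-1-oxopropan-2-yl)-1,3-dimethylcyclohexyl]acetate | OC[C@@H]1O[C@@]1(C)CC[C@@H]2[C@@](C)(CC(=O)OC)[C@H](C(C)(C)C(=O)OC)CC[C@@]2(C)O | intermediate
25 | methyl 2-[(2R,4aR,5S,6R,8aR)-2-[(1S)-1,2-dihydroxyethyl]-5-(2-methoxy-2-oxoethyl)-2,5,8a-trimethyl-octahydro-2H-chromen-6-yl]-2-methylpropanoate | OC[C@H](O)[C@@]1(C)CC[C@@H]2[C@@](C)(CC(=O)OC)[C@H](C(C)(C)C(=O)OC)CC[C@@]2(C)O1 | intermediate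
26 | methyl 2-[(2R,4aR,5S,6R,8aR)-5-(2-methoxy-2-oxoethyl)-2,5,8a-trimethyl-2-[(4S)-2-sulfanylidene-1,3-dioxolan-4-yl]-octahydro-2H-chromen-6-yl]-2-methylpropanoate | S=C1OC[C@H](O1)[C@@]2(C)CC[C@@H]3[C@@](C)(CC(=O)OC)[C@H](C(C)(C)C(=O)OC)CC[C@@]3(C)O2 | intermediate
27 | methyl 2-[(2R,4aR,5S,6R,8aR)-2-ethenyl-5-(2-methoxy-2-oxoethyl)-2,5,8a-trimethyl-octahydro-2H-chromen-6-yl]-2-methylpropanoate | C=C[C@@]1(C)CC[C@@H]2[C@@](C)(CC(=O)OC)[C@H](C(C)(C)C(=O)OC)CC[C@@]2(C)O1 | intermediate
28 | 2-[(2R,4aR,5S,6R,8aR)-5-(carboxymethyl)-2-ethenyl-2,5,8a-trimethyl-octahydro-2H-chromen-6-yl]-2-methylpropanoic acid | C=C[C@@]1(C)CC[C@@H]2[C@@](C)(CC(=O)O)[C@H](C(C)(C)C(=O)O)CC[C@@]2(C)O1 | target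

## Step count and least certain steps

Total step count: 17. Longest linear sequence: 17 steps (1 to 28; compounds 2, 4 and 9 are commercial).

**Step 14 (key step).** The most likely failure is that the opening drifts towards a free tertiary cation at C13. The hindered tertiary C8 hydroxyl has to build a 1,3-diaxial methyl/methyl contact as it attacks, and if this is slow, ionisation, proton loss from the cation or a hydride shift can take over, with loss of the inversion that carries the stereochemical information. Fallback: starting from 23, the primary hydroxyl is converted with methyl chloroformate and pyridine into the allylic methyl carbonate F8. Zerovalent palladium (Pd2(dba)3) with a chiral trans-1,2-diaminocyclohexane bis(2-diphenylphosphinobenzamide) ligand then ionises the carbonate. The C8 hydroxyl attacks the π-allyl unit at C13, the only position that gives a six-membered ring, and this delivers the vinyl-substituted pyran 27 directly (intramolecular Tsuji–Trost etherification). C13 would then be set by the ligand instead of by inversion, and steps 13 to 16 are bypassed.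

**Step 1.** The most likely failure is poor facial discrimination, because the α-methyl enone 1 lacks the α-hydrogen that usually helps to lock an enone on this type of catalyst, together with lower reactivity of the α-substituted enone. Fallback: 1 and 2 are combined with the achiral Lewis acid Me3SiNTf2 to give the racemic silyl enol ether F1. The alkylation of step 2 converts it into the racemic trans keto diester F2. Separation of the enantiomers by preparative chromatography on a chiral stationary phase returns 6.

**Step 4.** The most likely failure is slow oxidative addition and transmetalation at the triflate, which is flanked by the quaternary C10, so that hydrolysis of the triflate back to 6 or loss of the alkylborane by protodeboronation competes. Fallback: starting from 8, a Stille coupling with allyltributylstannane (Pd(PPh3)4, LiCl, THF, reflux) gives the skipped diene F3. Its terminal alkene alone is hydroborated with 9-BBN and oxidised with NaBO3 to the primary alcohol F4. Silylation with tert-butyldimethylsilyl chloride and imidazole returns 11.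

**Step 8.** The most likely failure is attack of water on the axial face of C8 if the ring twists to relieve strain around C9 and C10, which would give the C8 epimer. Fallback: starting from 15, epoxidation with m-chloroperbenzoic acid (NaHCO3, CH2Cl2) from the equatorial face gives the spiro-epoxide F5. MgI2 opens it at the CH2 carbon to the iodohydrin F6, and Bu3SnH with azobisisobutyronitrile removes the iodine by a radical chain to return 17. A hydride reagent is avoided because of the esters.

**Step 12.** The most likely failure is incomplete capture of the alkenylalane by formaldehyde, which leaves the protonated alkene after work-up, or methyl transfer from Me3Al to an ester carbonyl if the reaction has to be warmed. Fallback: starting from 21, the same carboalumination is run, and the alkenylalane 22 is quenched with I2 to give the (E)-vinyl iodide F7, a clean and fast capture. A Stille coupling of F7 with (tributylstannyl)methanol under zerovalent palladium (Pd(PPh3)4, dioxane, 80 °C) returns 23 with the alkene geometry retained.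

## Further compounds

F1 | step 1 | racemic methyl 2-methyl-2-[2-methyl-3-(trimethylsilyloxy)cyclohex-2-en-1-yl]propanoate | C[Si](C)(C)OC1=C(C)C(C(C)(C)C(=O)OC)CCC1
F2 | step 1 | racemic trans keto diester, methyl 2-[(1S*,2R*)-2-(1-methoxy-2-methyl-1-oxopropan-2-yl)-1-methyl-6-oxocyclohexyl]acetate (both enantiomers) | O=C1C(C)(CC(=O)OC)C(C(C)(C)C(=O)OC)CCC1
F3 | step 4 | methyl 2-[(1S,6R)-6-(1-methoxy-2-methyl-1-oxopropan-2-yl)-1-methyl-2-(prop-2-en-1-yl)cyclohex-2-en-1-yl]acetate | C=CCC1[C@@](C)(CC(=O)OC)[C@H](C(C)(C)C(=O)OC)CCC=1
F4 | step 4 | methyl 2-[(1S,6R)-2-(3-hydroxypropyl)-6-(1-methoxy-2-methyl-1-oxopropan-2-yl)-1-methylcyclohex-2-en-1-yl]acetate | OCCCC1[C@@](C)(CC(=O)OC)[C@H](C(C)(C)C(=O)OC)CCC=1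
F5 | step 8 | spiro-epoxide of 15 (oxirane oxygen on C8 where the hydroxyl of 17 sits, oxirane CH2 axial) | CC(C)(C)[Si](C)(C)OCCC[C@@H]1[C@@](C)(CC(=O)OC)[C@H](C(C)(C)C(=O)OC)CC[C@@]1(C2)O2
F6 | step 8 | iodohydrin (17 with CH2I in place of the C8 methyl group) | CC(C)(C)[Si](C)(C)OCCC[C@@H]1[C@@](C)(CC(=O)OC)[C@H](C(C)(C)C(=O)OC)CC[C@@]1(CI)O
F7 | step 12 | methyl 2-[(1S,2R,3R,6R)-3-hydroxy-2-[(3E)-4-iodo-3-methylbut-3-en-1-yl]-6-(1-methoxy-2-methyl-1-oxopropan-2-yl)-1,3-dimethylcyclohexyl]acetate | I/C=C(\C)CC[C@@H]1[C@@](C)(CC(=O)OC)[C@H](C(C)(C)C(=O)OC)CC[C@@]1(C)O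
F8 | step 14 | methyl carbonate of 23 at the primary allylic hydroxyl | COC(=O)OC/C=C(\C)CC[C@@H]1[C@@](C)(CC(=O)OC)[C@H](C(C)(C)C(=O)OC)CC[C@@]1(C)O
A1 | alternative 1 | tert-butyl 2-[(1S,2R)-2-(1-methoxy-2-methyl-1-oxopropan-2-yl)-1-methyl-6-oxocyclohexyl]acetate | O=C1[C@@](C)(CC(=O)OC(C)(C)C)[C@H](C(C)(C)C(=O)OC)CCC1
A2 | alternative 1 | tert-butyl bromoacetate | BrCC(=O)OC(C)(C)C
A3 | alternative 2 | methyl 2-[(2R,4aR,5S,6R,8aR)-2-[2-(tert-butyldimethylsilyloxy)ethyl]-5-(2-methoxy-2-oxoethyl)-2,5,8a-trimethyl-octahydro-2H-chromen-6-yl]-2-methylpropanoate | CC(C)(C)[Si](C)(C)OCC[C@@]1(C)CC[C@@H]2[C@@](C)(CC(=O)OC)[C@H](C(C)(C)C(=O)OC)CC[C@@]2(C)O1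
A4 | alternative 2 | methyl (4R,7E,11R)-13-(tert-butyldimethylsilyloxy)-11-hydroxy-4-(1-methoxy-2-methyl-1-oxopropan-2-yl)-7,11-dimethyl-3-methylidenetridec-7-enoate | C=C(CC(=O)OC)[C@H](C(C)(C)C(=O)OC)CC/C(C)=C/CC[C@@](C)(O)CCO[Si](C)(C)C(C)(C)C
A5 | alternative 2 | Co(salen), N,N′-bis(salicylidene)ethylenediamine complex of divalent cobalt | [Co+2].[O-]c1ccccc1C=NCCN=Cc1ccccc1[O-]
A6 | alternative 3 | ethyl (2R,5S,6R,8aR)-5-(2-tert-butoxy-2-oxoethyl)-6-(1-methoxy-2-methyl-1-oxopropan-2-yl)-2,5,8a-trimethyl-3,5,6,7,8,8a-hexahydro-2H-chromene-2-carboxylate | CCOC(=O)[C@@]1(C)CC=C2[C@@](C)(CC(=O)OC(C)(C)C)[C@H](C(C)(C)C(=O)OC)CC[C@@]2(C)O1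
A7 | alternative 3 | tert-butyl 2-[(1S,6R)-2-ethenyl-6-(1-methoxy-2-methyl-1-oxopropan-2-yl)-1,3-dimethylcyclohex-2-en-1-yl]acetate | C=CC1[C@@](C)(CC(=O)OC(C)(C)C)[C@H](C(C)(C)C(=O)OC)CCC(C)=1
A8 | alternative 3 | ethyl pyruvate | CCOC(=O)C(C)=O
A9 | alternative 3 | Cu(OTf)2, copper bis(trifluoromethanesulfonate) | [Cu+2].[O-]S(=O)(=O)C(F)(F)F.[O-]S(=O)(=O)C(F)(F)F
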